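The target is cut at the tertiary alkyl C–O bond of its ester. The acid half comes from 3,5-dibromo-4-hydroxybenzoic acid (1), used as its acetate 2; the alcohol half comes from (1S,5S)-sabinene (3). The feature exploited is the homoallylic array in the cyclohexene ring: the quaternary carbon bearing oxygen and isopropyl lies one CH2 away from the methyl-substituted ring C=C, which maps onto the cyclopropylcarbinyl unit C4–C5–C1 of 3. One acid-catalysed addition of 2 to 3 opens the internal C1–C5 bond, forms the C–O bond with inversion at C1 and thereby delivers ring alkene and sole stereocentre of ester 4. The bromines of 4 are finally exchanged for prenyl groups.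

Key step: step 2

Remark: (1S,5S)-sabinene (the levorotatory enantiomer) is assumed to be purchasable in high enantiomeric purity, to be confirmed by chiral GC; inversion at its C1 was checked to give the (R) configuration of the target, and the phenol of 1 is masked as an acetate so that the acid dissolves in CH2Cl2 and offers only the carboxyl group as nucleophile.

Step 1
Reactants: 1 3,5-dibromo-4-hydroxybenzoic acid
Product: 2 4-acetoxy-3,5-dibromobenzoic acid
Conditions: Ac2O (3 equiv), H2SO4 (cat.), 60 °C; then H2O, 0 °C
Reagents that add atoms: acetic anhydride, CC(=O)OC(C)=O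
Why: Acid-catalysed O-acetylation of a phenol by an anhydride (esterification) is reliable even for the hindered, electron-poor 2,6-dibromophenol, leaves the carboxyl group free after the aqueous quench, and turns the hydrogen-bonded hydroxy acid into a CH2Cl2-soluble acid; no stereocentre is involved.

Step 2
Reactants: 3 (1S,5S)-sabinene [(1S,5S)-4-methylidene-1-(propan-2-yl)bicyclo[3.1.0]hexane]; 2 4-acetoxy-3,5-dibromobenzoic acid
Product: 4 (R)-terpinen-4-yl 4-acetoxy-3,5-dibromobenzoate [(1R)-4-methyl-1-(propan-2-yl)cyclohex-3-en-1-yl ester]
Conditions: 2 (2.5 equiv), HNTf2 (5 mol %), CH2Cl2, slow addition of 3, −60 → −40 °C; then Et3N (10 mol %), −60 °C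
Reagents that add atoms: none
Why: Proposed new method: HNTf2 protonates the exocyclic methylene carbon of 3 to give the tertiary cyclopropylcarbinyl cation at C4 (sabinene numbering), whose charge is shared with the internal C1–C5 bond, and the carbonyl oxygen of 2 attacks C1 on the face opposite C5 while that bond breaks, so the C–O bond and the C4=C5 alkene arise together. The closest known reaction type is the acid-catalysed addition of water or carboxylic acids to sabinene and related alkenes with cyclopropylcarbinyl-to-homoallyl opening, which is not established as an enantiospecific route to tertiary aryl esters. No ring is closed: the cyclohexene is unveiled by fragmentation of the bicyclo[3.1.0]hexane, not by cyclisation. The one stereocentre of 4 is the former C1 of 3 and is set by inversion at that carbon (substrate control, chirality transfer from C1 while C5 becomes sp2), which should turn (1S,5S)-3 into the (R) ester. The step needs capture at C1 before the bridged ion relaxes to the planar, achiral terpinen-4-yl cation or loses a proton to menthadienes; excess dissolved 2 in a weakly polar solvent, low temperature, a catalytic amount of acid and a cold basic quench are meant to secure this, and any ester formed reversibly at C4 can re-ionise to the same chiral cation. Chemoselectivity rests on the acetate, which removes the phenol oxygen as a nucleophile, and on bromine standing in for the acid-labile prenyl groups.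

Step 3
Reactants: 4 (R)-terpinen-4-yl 4-acetoxy-3,5-dibromobenzoate; 5 prenylboronic acid pinacol ester [4,4,5,5-tetramethyl-2-(3-methylbut-2-en-1-yl)-1,3,2-dioxaborolane]
Product: 7 (R)-terpinen-4-yl 4-hydroxy-3,5-bis(3-methylbut-2-en-1-yl)benzoate (CNP0120997.1), via dibromophenol 6 (not isolated)
Conditions: K3PO4 (6 equiv), THF/H2O, 23 °C, 1 h; then 5 (3 equiv), Pd(OAc)2 (5 mol %), tBuXPhos (2-di-tert-butylphosphino-2′,4′,6′-triisopropylbiphenyl, 10 mol %), 60 °C
Reagents that add atoms: none
Why: The aryl acetate, activated by its acidic 2,6-dibromophenoxide leaving group, is saponified by aqueous phosphate while the hindered tertiary benzoate is untouched, and phenoxide 6 then undergoes a twofold allyl–aryl Suzuki–Miyaura coupling in which zerovalent palladium (from Pd(OAc)2) carrying the bulky di-tert-butyl biarylphosphine lets the σ-allyl intermediate settle on its primary carbon before reductive elimination, so linear prenyl groups are expected; the stereocentre is remote from all bond changes.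

Compound list
1 | 3,5-dibromo-4-hydroxybenzoic acid | OC(=O)c1cc(Br)c(O)c(Br)c1 | starting material
2 | 4-acetoxy-3,5-dibromobenzoic acid | CC(=O)Oc1c(Br)cc(cc1Br)C(=O)O | intermediate
3 | (1S,5S)-sabinene, (1S,5S)-4-methylidene-1-(propan-2-yl)bicyclo[3.1.0]hexane | CC(C)[C@@]12CCC(=C)[C@@H]1C2 | starting material
4 | (R)-terpinen-4-yl 4-acetoxy-3,5-dibromobenzoate | CC(=O)Oc1c(Br)cc(cc1Br)C(=O)O[C@@]2(C(C)C)CC=C(C)CC2 | intermediate
5 | prenylboronic acid pinacol ester | CC(C)=CCB1OC(C)(C)C(C)(C)O1 | starting material
6 | (R)-terpinen-4-yl 3,5-dibromo-4-hydroxybenzoate (present in the flask as its potassium phenoxide) | O=C(O[C@@]1(C(C)C)CC=C(C)CC1)c1cc(Br)c(O)c(Br)c1 | intermediate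
7 | (R)-terpinen-4-yl 4-hydroxy-3,5-bis(3-methylbut-2-en-1-yl)benzoate, CNP0120997.1 | CC(C)=CCc1cc(C(=O)O[C@@]2(C(C)C)CC=C(C)CC2)cc(CC=C(C)C)c1O | target

Total step count: 3. Longest linear sequence: 3 steps (1 → 2 → 4 → 7).

Steps most likely to fail

Step 2 (carries the new-method label). The bridged cation may relax to the open, planar terpinen-4-yl cation or lose a proton before it is trapped, so that chirality transfer is incomplete and elimination competes; the tertiary ester may also re-ionise under the acid. The fallback uses known chemistry, sets out from 2 and comes back at 4. Acid 2 is converted with oxalyl chloride and catalytic DMF in CH2Cl2 into 4-acetoxy-3,5-dibromobenzoyl chloride F1. Purchased (R)-(−)-terpinen-4-ol, its enantiomeric purity checked by chiral GC, is deprotonated with n-BuLi in THF at −78 °C. The lithium alkoxide is added slowly to F1 at −78 °C, so that it always meets excess acid chloride and the aryl acetate is spared. This acylation of a tertiary alkoxide by an aroyl chloride should give 4 with the stereocentre bought instead of made, and the route continues with step 3.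

Step 3. Linear selectivity in the allyl transfer may be lost through reductive elimination from the tertiary σ-allyl isomer, and the second coupling at the electron-rich phenoxide may stall or give way to protodebromination. The fallback sets out from 4 and comes back at 7. After the same phosphate unmasking, twofold Suzuki–Miyaura coupling with allylboronic acid pinacol ester (Pd(dppf)Cl2, K3PO4, THF/H2O, 60 °C) raises no linear/branched question and should give (R)-terpinen-4-yl 3,5-diallyl-4-hydroxybenzoate F2. Cross-metathesis of both terminal alkenes with excess 2-methylbut-2-ene under the second-generation Grubbs catalyst RuCl2(=CHPh)(PCy3)(H2IMes) in CH2Cl2 at 40 °C then turns each allyl into a prenyl group and gives 7; the trisubstituted ring alkene should be inert to metathesis.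

Step 1. O-acylation of the hindered, weakly nucleophilic phenol may be incomplete, or acyl transfer to the carboxyl group may compete. The fallback replaces the acyl mask by a silyl ether, sets out from 1 and comes back at 6.
- Exhaustive silylation of 1 (TIPSOTf, 2,6-lutidine, CH2Cl2) should give triisopropylsilyl 3,5-dibromo-4-(triisopropylsilyloxy)benzoate F3.
- Mild hydrolysis of the silyl ester alone (AcOH, THF/H2O) frees 3,5-dibromo-4-(triisopropylsilyloxy)benzoic acid F4.
- F4, freely soluble in cold CH2Cl2, takes the place of 2 in the sabinene addition of step 2 and should give (R)-terpinen-4-yl 3,5-dibromo-4-(triisopropylsilyloxy)benzoate F5.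
- Bu4NF in THF at 0 °C removes the silyl group to give 6, which is then isolated and enters the coupling stage of step 3.

Further compounds
F1 | step 2 | 4-acetoxy-3,5-dibromobenzoyl chloride | CC(=O)Oc1c(Br)cc(cc1Br)C(Cl)=O
F2 | step 3 | (R)-terpinen-4-yl 3,5-diallyl-4-hydroxybenzoate | C=CCc1cc(cc(CC=C)c1O)C(=O)O[C@@]1(C(C)C)CC=C(C)CC1
F3 | step 1 | triisopropylsilyl 3,5-dibromo-4-(triisopropylsilyloxy)benzoate | CC(C)[Si](C(C)C)(C(C)C)OC(=O)c1cc(Br)c(O[Si](C(C)C)(C(C)C)C(C)C)c(Br)c1
F4 | step 1 | 3,5-dibromo-4-(triisopropylsilyloxy)benzoic acid | OC(=O)c1cc(Br)c(O[Si](C(C)C)(C(C)C)C(C)C)c(Br)c1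
F5 | step 1 | (R)-terpinen-4-yl 3,5-dibromo-4-(triisopropylsilyloxy)benzoate | CC(C)[Si](C(C)C)(C(C)C)Oc1c(Br)cc(cc1Br)C(=O)O[C@@]1(C(C)C)CC=C(C)CC1
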